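**Retrosynthetic overview**

- Numbering runs C1–C19 from the pentyl end: the oxolane is O1/C6/C7/C8/C9, the free hydroxyl is on C7 and the laurate on C10. The strategy rests on the C7 carbinol lying between C6 and C8 inside this ring: it is taken back to a ring ketone and then to a C7=C8 silyl enol ether, so that the acyclic C6–O1–C9 ether left behind already carries both ring stereocentres.
- Late disconnections: C10–O ester (lauroylation), C10–C11 (chelation-controlled addition of non-8-enylmagnesium bromide to the C10 aldehyde), C7–H (hydride delivered anti to the C6 pentyl group).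
- Ring formation (the only ring): ring-closing metathesis of the C9 vinyl group onto the C7 triethylsilyl enol ether closes the 2,5-dihydrofuran through C7=C8.
- Diene: SN2 ether union, with inversion at C6, of (R)-1-(PMB-oxy)but-3-en-2-ol (from (S)-glycidol) and methyl (R)-2-triflyloxyheptanoate (from methyl (R)-glycidate and butylmagnesium chloride), then ester → Weinreb amide → methyl ketone → kinetic silyl enol ether.

Key step: step 9

Remark: metal alkoxides that are only the conjugate base of a step's product before aqueous work-up, and catalytic ruthenium intermediates, are not numbered.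

**Route**

Step 1
Reactants: 1 (S)-glycidol, (2S)-oxiran-2-ylmethanol
Product: 2 (2R)-2-{[(4-methoxybenzyl)oxy]methyl}oxirane
Conditions: NaH, PMBCl, Bu4NI (cat.), THF–DMF, 0 °C → rt
Reagents that add atoms: 4-methoxybenzyl chloride, COc1ccc(CCl)cc1
Why: Williamson etherification of the primary alkoxide with the benzylic chloride leaves the epoxide and its stereocentre untouched (a Payne shift of glycidol alkoxide is degenerate and returns the same enantiomer), the change of descriptor from S to R being a matter of CIP priorities only.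

Step 2
Reactants: 2 (2R)-2-{[(4-methoxybenzyl)oxy]methyl}oxirane
Product: 4 (2R)-1-[(4-methoxybenzyl)oxy]but-3-en-2-ol, via sulfonium betaine 3 (not isolated)
Conditions: Me3S+ I−, n-BuLi, THF, −10 °C → rt
Reagents that add atoms: trimethylsulfonium iodide, C[S+](C)C.[I-]
Why: Epoxide-to-allylic-alcohol homologation with dimethylsulfonium methylide, in which the ylide opens the epoxide at its CH2 terminus and a second equivalent triggers ylide-mediated syn-elimination of dimethyl sulfide from the betaine, should deliver the vinyl carbinol with the C9–O stereocentre untouched.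

Step 3
Reactants: 5 methyl (2R)-oxirane-2-carboxylate (methyl (R)-glycidate); 6 butylmagnesium chloride
Product: 7 methyl (2R)-2-hydroxyheptanoate
Conditions: CuBr·SMe2 (10 mol %), THF, −78 → −40 °C; aq NH4Cl
Reagents that add atoms: none
Why: Copper-catalysed SN2 opening of the glycidic ester by the Grignard reagent takes place at the unsubstituted C3 and faster than carbonyl addition at low temperature, so the C2 stereocentre (the future C6) is carried over unchanged as the (R)-α-hydroxy ester.

Step 4
Reactants: 7 methyl (2R)-2-hydroxyheptanoate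
Product: 8 methyl (2R)-2-{[(trifluoromethyl)sulfonyl]oxy}heptanoate
Conditions: Tf2O, 2,6-lutidine, CH2Cl2, −78 → 0 °C
Reagents that add atoms: trifluoromethanesulfonic anhydride, O=S(=O)(OS(=O)(=O)C(F)(F)F)C(F)(F)F
Why: O-Sulfonylation of the secondary alcohol with triflic anhydride and a hindered pyridine base breaks no bond at the stereocentre, so the (R)-triflate forms with retention and is used at once.

Step 5
Reactants: 4 (2R)-1-[(4-methoxybenzyl)oxy]but-3-en-2-ol; 8 methyl (2R)-2-{[(trifluoromethyl)sulfonyl]oxy}heptanoate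
Product: 10 methyl (2S)-2-({(2R)-1-[(4-methoxybenzyl)oxy]but-3-en-2-yl}oxy)heptanoate, via sodium alkoxide 9 (not isolated)
Conditions: NaH, THF, 0 °C; then 8, −40 → 0 °C
Reagents that add atoms: none
Why: Williamson-type SN2 displacement of the carbonyl-activated secondary triflate by the sodium alkoxide proceeds with inversion at C6 (R to S) while C9 of the nucleophile is not touched, which fixes the relative configuration of the two future ring carbons.

Step 6
Reactants: 10 methyl (2S)-2-({(2R)-1-[(4-methoxybenzyl)oxy]but-3-en-2-yl}oxy)heptanoate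
Product: 11 (2S)-N-methoxy-2-({(2R)-1-[(4-methoxybenzyl)oxy]but-3-en-2-yl}oxy)-N-methylheptanamide
Conditions: MeNH(OMe)·HCl, i-PrMgCl, THF, −20 °C
Reagents that add atoms: N,O-dimethylhydroxylamine hydrochloride, CNOC.Cl
Why: Weinreb amide formation by attack of the chloromagnesium amide of N,O-dimethylhydroxylamine on the methyl ester is an acyl substitution that is fast at −20 °C, where the weakly basic magnesium amide should not enolise the α-alkoxy C6 centre.

Step 7
Reactants: 11 (2S)-N-methoxy-2-({(2R)-1-[(4-methoxybenzyl)oxy]but-3-en-2-yl}oxy)-N-methylheptanamide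
Product: 13 (3S)-3-({(2R)-1-[(4-methoxybenzyl)oxy]but-3-en-2-yl}oxy)octan-2-one, via magnesium hemiaminal chelate 12 (not isolated)
Conditions: MeMgBr, THF, −78 → 0 °C; aq NH4Cl
Reagents that add atoms: methylmagnesium bromide, C[Mg]Br
Why: Weinreb ketone synthesis, in which the five-membered N-methoxy magnesium chelate holds the tetrahedral adduct until work-up, so that a single methyl group is delivered and the methyl ketone forms without over-addition or epimerisation.

Step 8
Reactants: 13 (3S)-3-({(2R)-1-[(4-methoxybenzyl)oxy]but-3-en-2-yl}oxy)octan-2-one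
Product: 15 triethyl{[(3S)-3-({(2R)-1-[(4-methoxybenzyl)oxy]but-3-en-2-yl}oxy)oct-1-en-2-yl]oxy}silane, via lithium enolate 14 (not isolated)
Conditions: LDA, THF, −78 °C; then TESCl, −78 → 0 °C; cold NaHCO3 work-up
Reagents that add atoms: chlorotriethylsilane, CC[Si](Cl)(CC)CC
Why: Kinetic enolisation with LDA at −78 °C removes a proton from the unhindered methyl group and not from the tertiary α-alkoxy C6–H (whose enolate would epimerise or undergo a [2,3]-Wittig shift), and O-silylation of the lithium enolate gives the 1,1-disubstituted triethylsilyl enol ether with C6 intact.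

Step 9
Reactants: 15 triethyl{[(3S)-3-({(2R)-1-[(4-methoxybenzyl)oxy]but-3-en-2-yl}oxy)oct-1-en-2-yl]oxy}silane
Product: 16 triethyl{[(2S,5R)-5-{[(4-methoxybenzyl)oxy]methyl}-2-pentyl-2,5-dihydrofuran-3-yl]oxy}silane
Conditions: (H2IMes)(PCy3)Cl2Ru=CHPh (second-generation Grubbs catalyst, 5–10 mol %), degassed PhH (0.01 M), 65 °C
Reagents that add atoms: none
Why: Ring-closing olefin metathesis by the Chauvin mechanism: the ruthenium benzylidene initiates at the monosubstituted C9 vinyl group, the resulting alkylidene adds intramolecularly [2+2] across the C7=CH2 bond of the silyl enol ether, and cycloreversion of the ruthenacyclobutane forms C7=C8 and a ruthenium methylidene that carries the chain, ethylene being lost. The closest known reaction type is the ring-closing metathesis of silyl enol ether dienes to cyclic silyl enol ethers with N-heterocyclic-carbene ruthenium catalysts. The single ring (O1, C6, C7, C8, C9) closes as a five-membered 2,5-dihydrofuran from a 1,6-diene through the C7=C8 bond. No stereocentre is created; C6 (S) and C9 (R), fixed as the 2,5-trans pair by the invertive etherification, are only carried through. The step needs ring closure to outrun intermolecular metathesis at the vinyl group and needs the enol ether and the C6–H to stay intact: the 1,6-diene spacing and high dilution favour five-ring closure, the hindered enol ether olefin should not homodimerise, and the neutral, aprotic, base-free medium offers no path for enolisation or desilylation.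

Step 10
Reactants: 16 triethyl{[(2S,5R)-5-{[(4-methoxybenzyl)oxy]methyl}-2-pentyl-2,5-dihydrofuran-3-yl]oxy}silane
Product: 17 (2S,5R)-5-{[(4-methoxybenzyl)oxy]methyl}-2-pentyloxolan-3-one
Conditions: 0.5 M HCl (aq), THF, 0 °C
Reagents that add atoms: none
Why: Mild acid hydrolysis of the silyl enol ether (C8 protonation, loss of silanol) unmasks the oxolan-3-one without creating a stereocentre, and the brief, cold, weakly acidic conditions should not enolise the ketone toward C6.

Step 11
Reactants: 17 (2S,5R)-5-{[(4-methoxybenzyl)oxy]methyl}-2-pentyloxolan-3-one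
Product: 18 (2S,3S,5R)-5-{[(4-methoxybenzyl)oxy]methyl}-2-pentyloxolan-3-ol
Conditions: LiBH(s-Bu)3, THF, −78 °C; aq NH4Cl
Reagents that add atoms: none
Why: Substrate-controlled ketone reduction with the bulky hydride LiBH(s-Bu)3, which approaches the ring carbonyl on the face anti to the adjacent C6 pentyl group, should set C7 as S with the hydroxyl cis to the pentyl chain.

Step 12
Reactants: 18 (2S,3S,5R)-5-{[(4-methoxybenzyl)oxy]methyl}-2-pentyloxolan-3-ol
Product: 19 tert-butyl{[(2S,3S,5R)-5-{[(4-methoxybenzyl)oxy]methyl}-2-pentyloxolan-3-yl]oxy}dimethylsilane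
Conditions: TBSOTf, 2,6-lutidine, CH2Cl2, −78 → 0 °C
Reagents that add atoms: tert-butyldimethylsilyl trifluoromethanesulfonate, CC(C)(C)[Si](C)(C)OS(=O)(=O)C(F)(F)F
Why: Silyl ether formation with the silyl triflate and 2,6-lutidine protects the hindered secondary C7 hydroxyl without touching any stereocentre or the PMB ether.

Step 13
Reactants: 19 tert-butyl{[(2S,3S,5R)-5-{[(4-methoxybenzyl)oxy]methyl}-2-pentyloxolan-3-yl]oxy}dimethylsilane
Product: 20 [(2R,4S,5S)-4-{[tert-butyl(dimethyl)silyl]oxy}-5-pentyloxolan-2-yl]methanol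
Conditions: DDQ, CH2Cl2–pH 7 buffer, 0 °C → rt
Reagents that add atoms: none
Why: Oxidative cleavage of the PMB ether by DDQ (hydride abstraction from the electron-rich benzylic position and hydrolysis of the oxocarbenium ion) frees the primary C10 alcohol and leaves the TBS ether and the oxolane untouched.

Step 14
Reactants: 20 [(2R,4S,5S)-4-{[tert-butyl(dimethyl)silyl]oxy}-5-pentyloxolan-2-yl]methanol
Product: 21 (2R,4S,5S)-4-{[tert-butyl(dimethyl)silyl]oxy}-5-pentyloxolane-2-carbaldehyde
Conditions: Dess–Martin periodinane, NaHCO3, CH2Cl2, 0 °C → rt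
Reagents that add atoms: none
Why: Dess–Martin oxidation under bicarbonate buffering gives the α-alkoxy aldehyde under near-neutral conditions that should not epimerise C9, the crude aldehyde being used directly.

Step 15
Reactants: 21 (2R,4S,5S)-4-{[tert-butyl(dimethyl)silyl]oxy}-5-pentyloxolane-2-carbaldehyde; 22 9-bromonon-1-ene
Product: 24 (1R)-1-[(2R,4S,5S)-4-{[tert-butyl(dimethyl)silyl]oxy}-5-pentyloxolan-2-yl]dec-9-en-1-ol, via non-8-enylmagnesium bromide 23 (not isolated)
Conditions: 22, Mg, Et2O, rt → reflux; then 21, MgBr2·OEt2, CH2Cl2–Et2O, −78 °C; aq NH4Cl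
Reagents that add atoms: none
Why: Cram-chelate-controlled Grignard addition, in which magnesium bridges the aldehyde oxygen and ring oxygen O1 and the alkyl group attacks the locked carbonyl on the face of the C9 hydrogen, away from ring carbon C8, should set C10 as R (threo to C9).

Step 16
Reactants: 24 (1R)-1-[(2R,4S,5S)-4-{[tert-butyl(dimethyl)silyl]oxy}-5-pentyloxolan-2-yl]dec-9-en-1-ol; 25 dodecanoyl chloride
Product: 26 (1R)-1-[(2R,4S,5S)-4-{[tert-butyl(dimethyl)silyl]oxy}-5-pentyloxolan-2-yl]dec-9-en-1-yl dodecanoate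
Conditions: pyridine, DMAP (cat.), CH2Cl2, 0 °C → rt
Reagents that add atoms: none
Why: DMAP-catalysed acylation (acyl transfer from the acylpyridinium ion) esterifies the only free hydroxyl, at C10, with retention since no C–O bond of the stereocentre is broken.

Step 17
Reactants: 26 (1R)-1-[(2R,4S,5S)-4-{[tert-butyl(dimethyl)silyl]oxy}-5-pentyloxolan-2-yl]dec-9-en-1-yl dodecanoate
Product: 27 (1R)-1-[(2R,4S,5S)-4-hydroxy-5-pentyloxolan-2-yl]dec-9-en-1-yl dodecanoate (CNP0219213.1)
Conditions: HF·pyridine, pyridine, THF, 0 °C → rt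
Reagents that add atoms: none
Why: Fluoride-mediated desilylation with buffered HF·pyridine cleaves the Si–O bond of the TBS ether while the laurate ester, the terminal alkene and all four stereocentres are left untouched.

**Compound list**

1 | (S)-glycidol, (2S)-oxiran-2-ylmethanol | OC[C@H]1CO1 | starting material
2 | (2R)-2-{[(4-methoxybenzyl)oxy]methyl}oxirane | COc1ccc(COC[C@H]2CO2)cc1 | intermediate
3 | (2R)-4-(dimethylsulfonio)-1-[(4-methoxybenzyl)oxy]butan-2-olate (sulfonium betaine, not isolated) | C[S+](C)CC[C@@H]([O-])COCc1ccc(OC)cc1 | intermediate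
4 | (2R)-1-[(4-methoxybenzyl)oxy]but-3-en-2-ol | COc1ccc(COC[C@H](O)C=C)cc1 | intermediate
5 | methyl (2R)-oxirane-2-carboxylate | COC(=O)[C@H]1CO1 | starting material
6 | butylmagnesium chloride | CCCC[Mg]Cl | starting material
7 | methyl (2R)-2-hydroxyheptanoate | CCCCC[C@@H](O)C(=O)OC | intermediate
8 | methyl (2R)-2-{[(trifluoromethyl)sulfonyl]oxy}heptanoate | CCCCC[C@@H](OS(=O)(=O)C(F)(F)F)C(=O)OC | intermediate
9 | sodium (2R)-1-[(4-methoxybenzyl)oxy]but-3-en-2-olate (not isolated) | COc1ccc(COC[C@H]([O-])C=C)cc1.[Na+] | intermediate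
10 | methyl (2S)-2-({(2R)-1-[(4-methoxybenzyl)oxy]but-3-en-2-yl}oxy)heptanoate | CCCCC[C@H](O[C@H](C=C)COCc1ccc(OC)cc1)C(=O)OC | intermediate
11 | (2S)-N-methoxy-2-({(2R)-1-[(4-methoxybenzyl)oxy]but-3-en-2-yl}oxy)-N-methylheptanamide | CCCCC[C@H](O[C@H](C=C)COCc1ccc(OC)cc1)C(=O)N(C)OC | intermediate
12 | bromomagnesium alkoxide of the tetrahedral methyl adduct of 11 (magnesium hemiaminal chelate, new carbon unassigned, not isolated) | CCCCC[C@H](O[C@H](C=C)COCc1ccc(OC)cc1)C(C)(O[Mg]Br)N(C)OC | intermediate
13 | (3S)-3-({(2R)-1-[(4-methoxybenzyl)oxy]but-3-en-2-yl}oxy)octan-2-one | CCCCC[C@H](O[C@H](C=C)COCc1ccc(OC)cc1)C(C)=O | intermediate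
14 | lithium (3S)-3-({(2R)-1-[(4-methoxybenzyl)oxy]but-3-en-2-yl}oxy)oct-1-en-2-olate (not isolated) | CCCCC[C@H](O[C@H](C=C)COCc1ccc(OC)cc1)C(=C)O[Li] | intermediate
15 | triethyl{[(3S)-3-({(2R)-1-[(4-methoxybenzyl)oxy]but-3-en-2-yl}oxy)oct-1-en-2-yl]oxy}silane | CCCCC[C@H](O[C@H](C=C)COCc1ccc(OC)cc1)C(=C)O[Si](CC)(CC)CC | intermediate
16 | triethyl{[(2S,5R)-5-{[(4-methoxybenzyl)oxy]methyl}-2-pentyl-2,5-dihydrofuran-3-yl]oxy}silane | COc1ccc(COC[C@H]2C=C(O[Si](CC)(CC)CC)[C@H](CCCCC)O2)cc1 | intermediate
17 | (2S,5R)-5-{[(4-methoxybenzyl)oxy]methyl}-2-pentyloxolan-3-one | COc1ccc(COC[C@H]2CC(=O)[C@H](CCCCC)O2)cc1 | intermediate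
18 | (2S,3S,5R)-5-{[(4-methoxybenzyl)oxy]methyl}-2-pentyloxolan-3-ol | COc1ccc(COC[C@H]2C[C@H](O)[C@H](CCCCC)O2)cc1 | intermediate
19 | tert-butyl{[(2S,3S,5R)-5-{[(4-methoxybenzyl)oxy]methyl}-2-pentyloxolan-3-yl]oxy}dimethylsilane | COc1ccc(COC[C@H]2C[C@H](O[Si](C)(C)C(C)(C)C)[C@H](CCCCC)O2)cc1 | intermediate
20 | [(2R,4S,5S)-4-{[tert-butyl(dimethyl)silyl]oxy}-5-pentyloxolan-2-yl]methanol | OC[C@H]1C[C@H](O[Si](C)(C)C(C)(C)C)[C@H](CCCCC)O1 | intermediate
21 | (2R,4S,5S)-4-{[tert-butyl(dimethyl)silyl]oxy}-5-pentyloxolane-2-carbaldehyde | O=C[C@H]1C[C@H](O[Si](C)(C)C(C)(C)C)[C@H](CCCCC)O1 | intermediate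
22 | 9-bromonon-1-ene | C=CCCCCCCCBr | starting material
23 | non-8-enylmagnesium bromide (not isolated) | C=CCCCCCCC[Mg]Br | intermediate
24 | (1R)-1-[(2R,4S,5S)-4-{[tert-butyl(dimethyl)silyl]oxy}-5-pentyloxolan-2-yl]dec-9-en-1-ol | C=CCCCCCCC[C@@H](O)[C@H]1C[C@H](O[Si](C)(C)C(C)(C)C)[C@H](CCCCC)O1 | intermediate
25 | dodecanoyl chloride | CCCCCCCCCCCC(=O)Cl | starting material
26 | (1R)-1-[(2R,4S,5S)-4-{[tert-butyl(dimethyl)silyl]oxy}-5-pentyloxolan-2-yl]dec-9-en-1-yl dodecanoate | C=CCCCCCCC[C@@H](OC(=O)CCCCCCCCCCC)[C@H]1C[C@H](O[Si](C)(C)C(C)(C)C)[C@H](CCCCC)O1 | intermediate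
27 | (1R)-1-[(2R,4S,5S)-4-hydroxy-5-pentyloxolan-2-yl]dec-9-en-1-yl dodecanoate (CNP0219213.1) | C=CCCCCCCC[C@@H](OC(=O)CCCCCCCCCCC)[C@H]1C[C@H](O)[C@H](CCCCC)O1 | target

**Step count and risks**

Total step count: 17. Longest linear sequence: 15 steps (steps 1, 2 and 5–17; the branch through steps 3 and 4 is equally long).

Steps most likely to fail:

1. Step 9 (ring-closing metathesis). The electron-rich, 1,1-disubstituted silyl enol ether may engage the ruthenium alkylidene too slowly. That would leave time for intermolecular metathesis at the vinyl group, for double-bond migration by ruthenium hydride species, or for loss of the silyl group to traces of acid or moisture, which returns a methyl ketone that cannot cyclise. Fallback: set out from ester 10. Methylenation of the ester carbonyl with the Tebbe reagent Cp2Ti(μ-Cl)(μ-CH2)AlMe2 (THF–pyridine, −40 °C → rt) should give the hydrolytically more robust methyl enol ether diene F1, made without any enolisation. Ring closure of this alkyl enol ether with the Schrock alkylidene Mo(=CHCMe2Ph)(=N-2,6-i-Pr2C6H3)[OCMe(CF3)2]2 (benzene, rt) should give the 3-methoxy-2,5-dihydrofuran F2. Dilute aqueous HCl in THF at 0 °C then hydrolyses the enol ether, and the route is rejoined at ketone 17.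

2. Step 5 (ether union). The hindered secondary alkoxide may act as a base (E2 elimination of the triflate to the α,β-unsaturated ester) or attack the ester carbonyl, and triflate self-exchange could erode the configuration at C6 before substitution. Fallback: set out from alcohol 4. Its sodium alkoxide (excess NaH, THF–DMF, 0 °C → rt) is alkylated with the sodium salt of racemic 2-bromoheptanoic acid (CCCCCC(Br)C(=O)O), whose carboxylate suppresses acyl attack, to give the α-alkoxy acid F3 as both C2 epimers. Stereocontrol at C6 is given up in this variant. Amide coupling with MeNH(OMe)·HCl (EDC·HCl, HOBt, i-Pr2NEt, CH2Cl2) gives Weinreb amide 11 together with its (2R)-epimer F4, which is removed by chromatography; the route is rejoined at 11.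

3. Step 15 (Grignard addition). Incomplete chelation would let the open Felkin–Anh pathway compete and lower the facial selectivity at C10, and the basic reagent may enolise the α-alkoxy aldehyde and erode C9. Fallback: set out from aldehyde 21. Addition of Grignard reagent 23 in THF without a chelating additive gives alcohol 24 mixed with its (1S)-epimer F5. The mixture is oxidised with Dess–Martin periodinane to the single ketone F6, and reduction with LiBH(s-Bu)3 (THF, −78 °C) under non-chelating Felkin–Anh control, hydride arriving anti to the ring C–O bond, should give the threo alcohol; the route is rejoined at 24.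

**Further compounds**

F1 | step 9 | methyl enol ether diene, 1-methoxy-4-{[((2R)-2-{[(3S)-2-methoxyoct-1-en-3-yl]oxy}but-3-en-1-yl)oxy]methyl}benzene | CCCCC[C@H](O[C@H](C=C)COCc1ccc(OC)cc1)C(=C)OC
F2 | step 9 | 3-methoxy-2,5-dihydrofuran, (2S,5R)-3-methoxy-5-{[(4-methoxybenzyl)oxy]methyl}-2-pentyl-2,5-dihydrofuran | COc1ccc(COC[C@H]2C=C(OC)[C@H](CCCCC)O2)cc1
F3 | step 5 | α-alkoxy acid, 2-({(2R)-1-[(4-methoxybenzyl)oxy]but-3-en-2-yl}oxy)heptanoic acid (both C2 epimers) | CCCCCC(O[C@H](C=C)COCc1ccc(OC)cc1)C(=O)O
F4 | step 5 | (2R)-epimer of Weinreb amide 11, (2R)-N-methoxy-2-({(2R)-1-[(4-methoxybenzyl)oxy]but-3-en-2-yl}oxy)-N-methylheptanamide | CCCCC[C@@H](O[C@H](C=C)COCc1ccc(OC)cc1)C(=O)N(C)OC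
F5 | step 15 | (1S)-epimer of alcohol 24, (1S)-1-[(2R,4S,5S)-4-{[tert-butyl(dimethyl)silyl]oxy}-5-pentyloxolan-2-yl]dec-9-en-1-ol | C=CCCCCCCC[C@H](O)[C@H]1C[C@H](O[Si](C)(C)C(C)(C)C)[C@H](CCCCC)O1
F6 | step 15 | ketone, 1-[(2R,4S,5S)-4-{[tert-butyl(dimethyl)silyl]oxy}-5-pentyloxolan-2-yl]dec-9-en-1-one | C=CCCCCCCCC(=O)[C@H]1C[C@H](O[Si](C)(C)C(C)(C)C)[C@H](CCCCC)O1
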